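**Retrosynthetic overview**
1. The CHO group comes from a dimethyl acetal that is carried through ring formation and unmasked in the same pot, so no separate formylation is needed.
2. The pyrrole is the only ring and is formed last. Both C–N bonds come from ammonia and an acyclic γ-alkynyl α-keto acetal: N–C2 by condensation, N–C5 by 5-exo-dig addition. The outer alkyne carbon becomes C1' of the side chain.
3. The C24 alkynone comes from C(sp)–C(sp3) coupling of linolenyl iodide (C18) with 1,1-dimethoxyhex-5-yn-2-one (C6).
4. Linolenyl iodide comes from α-linolenic acid, which supplies all three Z-alkenes. The C6 alkynone comes from methylglyoxal dimethyl acetal and propargyl bromide.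

Assumption: the target has no stereocentre, so "single enantiomer" is read as the single (10Z,13Z,16Z) geometric isomer. That geometry is taken intact from α-linolenic acid. All polyene intermediates are handled under argon, in the dark, with a trace of BHT.

**Step 1**
Reactants: 1 α-linolenic acid, (9Z,12Z,15Z)-octadeca-9,12,15-trienoic acid
Product: 2 linolenyl alcohol = (9Z,12Z,15Z)-octadeca-9,12,15-trien-1-ol
Conditions: LiAlH4 (1.5 equiv), THF, 0 °C → rt, 2 h; H2O/15% NaOH work-up
Reagents that add atoms: none
Why: LiAlH4 hydride reduction takes a carboxylic acid to the primary alcohol without touching isolated alkenes, so the three Z-alkenes pass through unchanged and no stereocentre is formed.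

**Step 2**
Reactants: 2 linolenyl alcohol
Product: 3 linolenyl iodide = (3Z,6Z,9Z)-18-iodooctadeca-3,6,9-triene
Conditions: PPh3 (1.3 equiv), imidazole (1.5 equiv), I2 (1.25 equiv), CH2Cl2, 0 °C, 15 min; then 2, 0 °C → rt, 1 h, dark
Reagents that add atoms: iodine, II
Why: In this Appel-type (Garegg–Samuelsson) iodination the alkoxyphosphonium ion is displaced by iodide (SN2) at the primary carbon under near-neutral conditions, and pre-mixing I2 with PPh3 keeps free iodine away from the skipped triene.

**Step 3**
Reactants: 4 1,1-dimethoxypropan-2-one (methylglyoxal dimethyl acetal); 5 propargyl bromide (3-bromoprop-1-yne)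
Product: 7 1,1-dimethoxyhex-5-yn-2-one, via lithium enolate 6 (not isolated)
Conditions: 4 (1.2 equiv), LDA (1.1 equiv), THF, −78 °C, 45 min; then 5 (1.0 equiv), DMPU (2 equiv), −78 → −10 °C, 3 h
Reagents that add atoms: none
Why: In this kinetic lithium enolate alkylation, 4 enolises only at its CH3 group to a Li-chelated enolate, which displaces the reactive propargylic bromide by SN2 to give one regioisomer.

**Step 4**
Reactants: 3 linolenyl iodide; 7 1,1-dimethoxyhex-5-yn-2-one
Product: 8 (15Z,18Z,21Z)-1,1-dimethoxytetracosa-15,18,21-trien-5-yn-2-one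
Conditions: 7 (1.3 equiv), [(π-allyl)PdCl]2 (2.5 mol %), 1,3-bis(1-adamantyl)imidazolium chloride (5 mol %), CuI (7.5 mol %), Cs2CO3 (1.4 equiv), DMF–Et2O (1:2), 45 °C, 16 h, Ar
Reagents that add atoms: none
Why: In this alkyl Sonogashira coupling of an unactivated primary iodide, the bulky electron-rich NHC on Pd speeds oxidative addition and holds back β-hydride elimination, while carbonate at 45 °C is too weak to deprotonate the bis-allylic CH2 groups and leaves the ketone and acetal intact.

**Step 5**
Reactants: 8 (15Z,18Z,21Z)-1,1-dimethoxytetracosa-15,18,21-trien-5-yn-2-one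
Product: 11 mycalazal 20 = 5-[(10Z,13Z,16Z)-nonadeca-10,13,16-trien-1-yl]-1H-pyrrole-2-carbaldehyde, via ketimine 9 (not isolated), via pyrrole acetal 10 (not isolated)
Conditions: NH4OAc (5 equiv), IPrAuNTf2 (3 mol %), t-BuOH, 60 °C, 8 h, Ar, dark; then AcOH–H2O (1:1), rt, 1 h
Reagents that add atoms: ammonium acetate, CC(=O)[O-].[NH4+]; water, O
Why: Proposed new method: gold(I)-catalysed ammonia-transfer amino-cycloisomerisation of a γ-alkynyl α-keto acetal; the acetal-activated ketone condenses with the small amount of free NH3 held by the NH4OAc/AcOH buffer (low enough not to saturate gold) to give N–H ketimine 9 (first C–N bond), whose nitrogen adds anti and 5-exo-dig to the Au-bound alkyne (second C–N bond, ring closure); protodeauration and two prototropic shifts then aromatise to 10 and turn the outer alkyne carbon into the side-chain C1' methylene; the acetal resists ionisation while it sits next to the ketone and becomes labile (azafulvenium-stabilised) only once the pyrrole exists, so aqueous AcOH releases the aldehyde at the right moment; any alkyne that is instead hydrated through keto-group participation gives the 1,4-diketone, which the same NH4OAc converts to 10 by Paal–Knorr condensation, so both pathways converge; the nearest alkene is eight methylenes from the alkyne, so enyne cyclisation does not compete and no alkene geometry or stereocentre is touched; the closest known reaction types are the π-acid-catalysed pyrrole synthesis from 4-yn-1-ones with primary amines, the Ag/NH4OAc isoquinoline synthesis from 2-alkynylbenzaldehydes and the Paal–Knorr synthesis, none shown with an ammonium salt on a dialkyl-alkyne α-keto acetal to give an N–H 2-formylpyrrole directly.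

**Compound list**
1 | α-linolenic acid, (9Z,12Z,15Z)-octadeca-9,12,15-trienoic acid | CC/C=C\C/C=C\C/C=C\CCCCCCCC(=O)O | starting material
2 | linolenyl alcohol, (9Z,12Z,15Z)-octadeca-9,12,15-trien-1-ol | CC/C=C\C/C=C\C/C=C\CCCCCCCCO | intermediate
3 | linolenyl iodide, (3Z,6Z,9Z)-18-iodooctadeca-3,6,9-triene | CC/C=C\C/C=C\C/C=C\CCCCCCCCI | intermediate
4 | 1,1-dimethoxypropan-2-one (methylglyoxal dimethyl acetal) | CC(=O)C(OC)OC | starting material
5 | propargyl bromide, 3-bromoprop-1-yne | C#CCBr | starting material
6 | lithium 3,3-dimethoxyprop-1-en-2-olate (lithium enolate of 4) | [Li+].[O-]C(=C)C(OC)OC | intermediate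
7 | 1,1-dimethoxyhex-5-yn-2-one | C#CCCC(=O)C(OC)OC | intermediate
8 | (15Z,18Z,21Z)-1,1-dimethoxytetracosa-15,18,21-trien-5-yn-2-one | CC/C=C\C/C=C\C/C=C\CCCCCCCCC#CCCC(=O)C(OC)OC | intermediate
9 | (15Z,18Z,21Z)-1,1-dimethoxytetracosa-15,18,21-trien-5-yn-2-imine (N–H ketimine) | CC/C=C\C/C=C\C/C=C\CCCCCCCCC#CCCC(=N)C(OC)OC | intermediate
10 | 2-(dimethoxymethyl)-5-[(10Z,13Z,16Z)-nonadeca-10,13,16-trien-1-yl]-1H-pyrrole | CC/C=C\C/C=C\C/C=C\CCCCCCCCCc1ccc(C(OC)OC)[nH]1 | intermediate
11 | mycalazal 20, 5-[(10Z,13Z,16Z)-nonadeca-10,13,16-trien-1-yl]-1H-pyrrole-2-carbaldehyde | CC/C=C\C/C=C\C/C=C\CCCCCCCCCc1ccc(C=O)[nH]1 | target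

**Total step count:** 5. **Longest linear sequence:** 4 steps (1 → 2 → 3 → 8 → 11).

**Steps most likely to fail**

Step 5 (the proposed new step). Ammonia or acetate may bind the gold and stall alkyne activation. O-cyclisation to the furan or 6-endo closure may also compete. The fallback uses known chemistry, sets out from 8 and comes back at 10, and splits the event into two classical reactions. First, 8 is hydrated with keto-group participation (IPrAuCl/AgSbF6, 2 mol %, dioxane–H2O, 50 °C, no nitrogen base present). This gives (15Z,18Z,21Z)-1,1-dimethoxytetracosa-15,18,21-triene-2,5-dione F1. A standard Paal–Knorr condensation of F1 with NH4OAc in MeOH at rt to 40 °C then gives 10. Aqueous AcOH converts 10 to 11 as in step 5.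

Step 4. The enolisable, electrophilic ketone of 7 may undergo aldol or furan-forming side reactions with Cs2CO3. β-Hydride elimination from the alkyl-palladium species may also erode the yield. The fallback sets out from 3 and comes back at 8. It reverses the order of the two C–C bonds so that no ketone is exposed to the coupling.
- Propargyl alcohol is doubly deprotonated (n-BuLi, 2 equiv, THF–DMPU, −78 → 0 °C) to the dilithium salt of prop-2-yn-1-ol F2.
- F2 is alkylated with 3 to give (12Z,15Z,18Z)-henicosa-12,15,18-trien-2-yn-1-ol F3.
- CBr4/PPh3 converts F3 into (12Z,15Z,18Z)-1-bromohenicosa-12,15,18-trien-2-yne F4.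
- F4 is used in place of 5 to alkylate lithium enolate 6 (from 4 and LDA), which gives 8 directly.

Step 3. Proton exchange between product and enolate can cause dialkylation, and the small product is easily lost on isolation. The fallback sets out from 5 and comes back at 7, replacing the hard ketone enolate with a soft β-keto ester enolate. Commercial methyl 4,4-dimethoxy-3-oxobutanoate (COC(OC)C(=O)CC(=O)OC) is alkylated with 5 (K2CO3, acetone, reflux). This gives racemic methyl 2-(2,2-dimethoxyacetyl)pent-4-ynoate F5, whose stereocentre is removed in the next operation. Krapcho dealkoxycarbonylation (LiCl, wet DMSO, 130 °C) then gives 7.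

**Further compounds**
F1 | step 5 | (15Z,18Z,21Z)-1,1-dimethoxytetracosa-15,18,21-triene-2,5-dione | CC/C=C\C/C=C\C/C=C\CCCCCCCCCC(=O)CCC(=O)C(OC)OC
F2 | step 4 | dilithium salt of prop-2-yn-1-ol | [Li+].[Li+].[O-]CC#[C-]
F3 | step 4 | (12Z,15Z,18Z)-henicosa-12,15,18-trien-2-yn-1-ol | CC/C=C\C/C=C\C/C=C\CCCCCCCCC#CCO
F4 | step 4 | (12Z,15Z,18Z)-1-bromohenicosa-12,15,18-trien-2-yne | CC/C=C\C/C=C\C/C=C\CCCCCCCCC#CCBr
F5 | step 3 | methyl 2-(2,2-dimethoxyacetyl)pent-4-ynoate (racemic) | COC(=O)C(CC#C)C(=O)C(OC)OC
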